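**Assumption:** brandisianin A has no stereocentre and no E/Z-defined alkene (the prenyl alkene carries two identical methyl groups), so "single enantiomer" means the achiral structure given.

## Retrosynthetic overview

1. The last bond made is the aryl C4'–O bond of the prenyl ether: the target comes from the 4'-bromo-5,7-dihydroxy-2',5'-dimethoxyisoflavone and prenol by copper-catalysed C–O coupling on the unprotected polyphenol.
2. Ring C (the pyranone) is opened at O1–C2/C2–C3 (one carbon from DMF) and at the C4–C4a acyl bond, giving phloroglucinol and 4-bromo-2,5-dimethoxyphenylacetic acid.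
3. The C–Br bond comes from para-selective bromination of 2,5-dimethoxyphenylacetic acid.
4. Ring order: rings A and B are bought, ring C is the only ring built (step 2), and the acid-labile prenyl ether is installed last so it never meets the Lewis acid.

## Route

Step 1
Reactants: 1 2,5-dimethoxyphenylacetic acid
Product: 2 4-bromo-2,5-dimethoxyphenylacetic acid
Conditions: Br2 (1.05 equiv), AcOH, rt; pour into water, recrystallise
Reagents that add atoms: bromine, BrBr
Why: Electrophilic aromatic bromination goes to C4, which is para to the alkyl chain and ortho to the 5-OMe, the least hindered activated position of a 2-alkyl-1,4-dimethoxybenzene; the CH2CO2H group is untouched without a radical or acyl-halide pathway.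

Step 2
Reactants: 2 4-bromo-2,5-dimethoxyphenylacetic acid; 3 phloroglucinol (benzene-1,3,5-triol, dried)
Product: 5 3-(4-bromo-2,5-dimethoxyphenyl)-5,7-dihydroxy-4H-chromen-4-one, via bromo deoxybenzoin 4 (not isolated)
Conditions: BF3·OEt2 (neat, as solvent and Lewis acid), 85 °C; then DMF, MsCl, 70 °C; aq NaOAc
Reagents that add atoms: N,N-dimethylformamide, CN(C)C=O
Why: BF3-mediated Friedel–Crafts C-acylation of symmetrical phloroglucinol gives the deoxybenzoin as its BF2 chelate, whose methylene is formylated by the DMF/MsCl Vilsmeier-type reagent and closed through an ortho phenol with loss of dimethylamine (one-pot deoxybenzoin isoflavone synthesis); the aryl bromide and methyl ethers are inert and both ortho OH groups are equivalent, so one isomer forms.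

Step 3
Reactants: 5 3-(4-bromo-2,5-dimethoxyphenyl)-5,7-dihydroxy-4H-chromen-4-one; 6 prenol (3-methylbut-2-en-1-ol)
Product: 7 brandisianin A, 5,7-dihydroxy-3-[2,5-dimethoxy-4-(3-methylbut-2-enyloxy)phenyl]-4H-chromen-4-one
Conditions: CuI (10 mol %), N1,N2-bis(2,4,6-trimethoxyphenyl)oxalamide (20 mol %), NaOt-Bu (3.5 equiv), 6 (10 equiv), 1,4-dioxane, 80 °C, Ar; aq NH4Cl
Reagents that add atoms: none
Why: Proposed new method: an Ullmann-type copper-catalysed etherification, not yet shown on an unprotected 5,7-dihydroxychromone aryl bromide with a prenyl-type allylic alcohol; the dianionic oxalamide gives an electron-rich monovalent copper prenoxide that activates the electron-rich, ortho-methoxy aryl bromide (oxidative addition to trivalent copper, then C–O reductive elimination), while the 7- and 5-phenoxides of the substrate are vinylogous-carboxylate or chelated anions far less basic than prenoxide, so they should not compete against 10 equiv of alkoxide, and their charge deactivates C2 of the pyranone toward alkoxide attack; copper does not ionise the allyl aryl ether product as zerovalent palladium or nickel would, 80 °C is well below the Claisen threshold, and the site of etherification is fixed by the bromine so no phenol-selectivity problem arises; closest known reaction type: copper/oxalamide- or phenanthroline-catalysed coupling of aryl bromides with primary aliphatic alcohols.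

## Compound list

1 | 2,5-dimethoxyphenylacetic acid | COc1ccc(OC)c(CC(=O)O)c1 | starting material
2 | 4-bromo-2,5-dimethoxyphenylacetic acid | COc1cc(CC(=O)O)c(OC)cc1Br | intermediate
3 | phloroglucinol (benzene-1,3,5-triol) | Oc1cc(O)cc(O)c1 | starting material
4 | 2-(4-bromo-2,5-dimethoxyphenyl)-1-(2,4,6-trihydroxyphenyl)ethan-1-one (deoxybenzoin, formed in the flask in step 2) | COc1cc(CC(=O)c2c(O)cc(O)cc2O)c(OC)cc1Br | intermediate
5 | 3-(4-bromo-2,5-dimethoxyphenyl)-5,7-dihydroxy-4H-chromen-4-one (4'-bromo-5,7-dihydroxy-2',5'-dimethoxyisoflavone) | COc1cc(-c2coc3cc(O)cc(O)c3c2=O)c(OC)cc1Br | intermediate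
6 | prenol (3-methylbut-2-en-1-ol) | CC(C)=CCO | starting material
7 | brandisianin A, 5,7-dihydroxy-3-[2,5-dimethoxy-4-(3-methylbut-2-enyloxy)phenyl]-4H-chromen-4-one | COc1cc(-c2coc3cc(O)cc(O)c3c2=O)c(OC)cc1OCC=C(C)C | target

## Step count

Total steps: 3. Longest linear sequence: 3 (1 → 2 → 5 → 7).

## Steps most likely to fail, with fallbacks

**Step 3 (proposed new C–O coupling).** Risks are copper sequestration by the phenoxide/keto chelate, hydrodebromination, and base-induced opening of the pyranone. The fallback uses known chemistry, sets out from 5 and comes back at 7.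
- Miyaura borylation of 5 (B2pin2, Pd(dppf)Cl2, KOAc, 1,4-dioxane, 90 °C) gives the pinacol boronate 3-[2,5-dimethoxy-4-(4,4,5,5-tetramethyl-1,3,2-dioxaborolan-2-yl)phenyl]-5,7-dihydroxy-4H-chromen-4-one F1.
- Oxidation (NaBO3·4H2O, THF/H2O, rt) gives the phenol 5,7-dihydroxy-3-(4-hydroxy-2,5-dimethoxyphenyl)-4H-chromen-4-one F2.
- Williamson prenylation through the 7,4'-dianion (KOt-Bu 2.1 equiv, DMF, 0 °C, then prenyl bromide 1.0 equiv) gives 7. The more basic guaiacol-type 4'-phenoxide is the more nucleophilic site, ahead of the stabilised 7-phenoxide, and the chelated 5-OH stays protonated.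

**Step 2 (one-pot acylation and ring closure).** Risks are incomplete C-acylation or a messy formylative closure with the ortho-substituted ring B. The fallback replaces the BF3 acylation by a Houben–Hoesch reaction with isolation of the deoxybenzoin; it sets out from 2 and 3 and comes back at 4.
- 2 with SOCl2 gives 2-(4-bromo-2,5-dimethoxyphenyl)acetyl chloride F3.
- Concentrated aqueous NH3 gives 2-(4-bromo-2,5-dimethoxyphenyl)acetamide F4.
- Dehydration (TFAA, pyridine, 0 °C) gives 2-(4-bromo-2,5-dimethoxyphenyl)acetonitrile F5.
- Hoesch condensation with 3 (ZnCl2, HCl gas, Et2O, 0 °C) gives 2-(4-bromo-2,5-dimethoxyphenyl)-1-(2,4,6-trihydroxyphenyl)ethan-1-iminium chloride F6, which precipitates.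
- Hydrolysis (H2O, 100 °C) gives 4, now purified by crystallisation and ring-closed separately under the second stage of step 2 (BF3·OEt2, DMF, MsCl) to 5.

**Step 1 (bromination).** Risks are over-bromination or a minor 6-bromo isomer that co-crystallises with the acid. The fallback is a protect–brominate–deprotect sequence on a neutral, chromatographable ester; it sets out from 1 and comes back at 2.
- Fischer esterification (MeOH, cat. H2SO4, reflux) gives methyl 2-(2,5-dimethoxyphenyl)acetate F7.
- NBS in MeCN at rt gives methyl 2-(4-bromo-2,5-dimethoxyphenyl)acetate F8, purified by chromatography or crystallisation.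
- Saponification (LiOH, THF/H2O, then dilute HCl) returns 2.

## Further compounds

F1 | step 3 | 3-[2,5-dimethoxy-4-(4,4,5,5-tetramethyl-1,3,2-dioxaborolan-2-yl)phenyl]-5,7-dihydroxy-4H-chromen-4-one | COc1cc(-c2coc3cc(O)cc(O)c3c2=O)c(OC)cc1B1OC(C)(C)C(C)(C)O1
F2 | step 3 | 5,7-dihydroxy-3-(4-hydroxy-2,5-dimethoxyphenyl)-4H-chromen-4-one | COc1cc(-c2coc3cc(O)cc(O)c3c2=O)c(OC)cc1O
F3 | step 2 | 2-(4-bromo-2,5-dimethoxyphenyl)acetyl chloride | COc1cc(CC(=O)Cl)c(OC)cc1Br
F4 | step 2 | 2-(4-bromo-2,5-dimethoxyphenyl)acetamide | COc1cc(CC(N)=O)c(OC)cc1Br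
F5 | step 2 | 2-(4-bromo-2,5-dimethoxyphenyl)acetonitrile | COc1cc(CC#N)c(OC)cc1Br
F6 | step 2 | 2-(4-bromo-2,5-dimethoxyphenyl)-1-(2,4,6-trihydroxyphenyl)ethan-1-iminium chloride | COc1cc(CC(=[NH2+])c2c(O)cc(O)cc2O)c(OC)cc1Br.[Cl-]
F7 | step 1 | methyl 2-(2,5-dimethoxyphenyl)acetate | COC(=O)Cc1cc(OC)ccc1OC
F8 | step 1 | methyl 2-(4-bromo-2,5-dimethoxyphenyl)acetate | COC(=O)Cc1cc(OC)c(Br)cc1OC
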